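## Retrosynthetic overview

1. Target ⇐ its lactol O‑(1‑phenylethyl) ether, by hydrogenolysis of the auxiliary's own benzylic C–O bond (no bond to the lactol carbon is broken).
2. Depsidone acetal ⇐ depside, by dehydrogenative (anodic) phenoxyl‑radical C–O coupling that makes the diaryl ether bond and closes the seven‑membered ring.
3. Depside ⇐ A‑ring salicylic acid + B‑ring 3‑alkoxyphthalide phenol (ester bond).
4. Both halves ⇐ methyl orsellinate. A: O‑methylation, ortho‑formylation, saponification. B: acetylation, radical benzylic dibromination, hydrolysis to the hydroxyphthalide, acetalisation with one enantiomer of 1‑phenylethanol under crystallisation‑driven C‑3 equilibration (fixes the stereocentre).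
5. Methyl orsellinate ⇐ 2 × methyl acetoacetate. Ring order: both benzene rings (step 1) → phthalide lactol ring (step 7) → depsidone ring (step 10).

Assumption 1: the lactol carbon, (S) in the given SMILES, is the only stereocentre and can epimerise by ring–chain tautomerism, so it is carried as a configurationally stable mixed acetal, released only in the last step under neutral aprotic conditions, and the product is handled cold, free of acid, base and water.

Assumption 2: in step 8 the enantiomer of 1‑phenylethanol that makes the (3S) acetal the less soluble C‑3 epimer is chosen by trial; should this acetal not crystallise selectively, the two epimers are separated on silica and the (3R) epimer is returned to the same acid conditions.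

## Route

**Step 1**
Reactants: 1 methyl acetoacetate (two molecules)
Product: 3 methyl orsellinate (methyl 2,4-dihydroxy-6-methylbenzoate), via methyl 3,5,7-trioxooctanoate 2 (not isolated)
Conditions: NaH, THF, 0 °C; n‑BuLi, −78 °C → rt → reflux; aq. HCl
Reagents that add atoms: none
Why: Self‑condensation of the acetoacetate dianion (Claisen acylation at the γ‑carbon by a second ester, then intramolecular aldol condensation and enolisation) is a known one‑pot entry to this resorcylate.

**Step 2**
Reactants: 3 methyl orsellinate
Product: 4 methyl everninate (methyl 2-hydroxy-4-methoxy-6-methylbenzoate)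
Conditions: MeI (1.05 equiv), K2CO3 (1.1 equiv), acetone, reflux
Reagents that add atoms: iodomethane, CI
Why: Williamson etherification is selective for the 4‑OH because the 2‑OH is locked in a hydrogen bond to the ester carbonyl.

**Step 3**
Reactants: 4 methyl everninate
Product: 5 methyl 3-formyl-2-hydroxy-4-methoxy-6-methylbenzoate
Conditions: Cl2CHOMe (1.5 equiv), TiCl4 (2.2 equiv), CH2Cl2, −10 °C → rt; ice–water
Reagents that add atoms: dichloromethyl methyl ether, COC(Cl)Cl; water, O
Why: Rieche formylation in which the titanium phenoxide/ester chelate delivers the electrophile to C‑3, the only free position ortho to the phenol and also activated by the ortho methoxy group.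

**Step 4**
Reactants: 5 methyl 3-formyl-2-hydroxy-4-methoxy-6-methylbenzoate
Product: 6 3-formyl-2-hydroxy-4-methoxy-6-methylbenzoic acid
Conditions: LiOH·H2O (6 equiv), THF–H2O, 60 °C; then 1 M HCl, 0 °C
Reagents that add atoms: lithium hydroxide, [Li+].[OH-]
Why: Saponification of the hindered salicylate needs warming but the non‑enolisable, phenoxide‑deactivated aldehyde tolerates it, and cold acidification avoids decarboxylation.

**Step 5**
Reactants: 3 methyl orsellinate
Product: 7 methyl 2,4-diacetoxy-6-methylbenzoate
Conditions: Ac2O (3 equiv), pyridine, DMAP (cat.), rt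
Reagents that add atoms: acetic anhydride, CC(=O)OC(C)=O
Why: Acetylation of both phenols deactivates the ring so that the following bromination goes to the side chain and not to the nucleus.

**Step 6**
Reactants: 7 methyl 2,4-diacetoxy-6-methylbenzoate
Product: 8 methyl 2,4-diacetoxy-6-(dibromomethyl)benzoate
Conditions: NBS (2.3 equiv), AIBN (5 mol%), PhCF3, reflux, visible light
Reagents that add atoms: N‑bromosuccinimide, O=C1CCC(=O)N1Br
Why: Wohl–Ziegler radical bromination takes the only benzylic methyl group to the aldehyde oxidation level, as for methyl o‑toluate.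

**Step 7**
Reactants: 8 methyl 2,4-diacetoxy-6-(dibromomethyl)benzoate
Product: 9 rac‑3,5,7-trihydroxy-2-benzofuran-1(3H)-one (3,5,7-trihydroxyphthalide)
Conditions: 1 M aq. HCl–1,4‑dioxane (1:1), 90 °C
Reagents that add atoms: water, O
Why: Acid hydrolysis of the gem‑dibromide with participation of the ortho ester gives the aldehyde acid, which closes to the lactol while the aryl acetates are cleaved under the same conditions.

**Step 8**
Reactants: 9 rac‑3,5,7-trihydroxy-2-benzofuran-1(3H)-one
Product: 11 (3S)-5,7-dihydroxy-3-(1-phenylethoxy)-2-benzofuran-1(3H)-one, via (3R)-epimeric acetal 10 (not isolated)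
Conditions: 1‑phenylethanol (1.5 equiv, enantiomer giving the (3S) acetal on crystallisation), PPTS (10 mol%), 4 Å MS, 1,4‑dioxane–toluene, 70 °C; filter, concentrate, toluene–heptane, seed, 50 °C → rt with the acid still present; collect the solid
Reagents that add atoms: 1‑phenylethanol, CC(O)c1ccccc1
Why: Acid‑catalysed pseudo‑ester (mixed acetal) formation of the 3‑hydroxyphthalide gives both C‑3 epimers, which keep interconverting through the acyloxycarbenium (phthalidyl) ion in the presence of the free alcohol while the less soluble (3S) diastereomer crystallises, so a crystallisation‑induced diastereomer transformation (as known for 5‑alkoxy‑2(5H)‑furanone pseudo‑esters of chiral alcohols) drains epimer 10 into 11 and sets the stereocentre.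

**Step 9**
Reactants: 6 3-formyl-2-hydroxy-4-methoxy-6-methylbenzoic acid; 11 (3S)-5,7-dihydroxy-3-(1-phenylethoxy)-2-benzofuran-1(3H)-one
Product: 12 (3S)-7-hydroxy-1-oxo-3-(1-phenylethoxy)-1,3-dihydro-2-benzofuran-5-yl 3-formyl-2-hydroxy-4-methoxy-6-methylbenzoate (depside)
Conditions: DCC (1.1 equiv), DMAP (5 mol%), CH2Cl2, 0 °C → rt
Reagents that add atoms: none
Why: Steglich esterification goes to the 5‑OH, the only phenol that is neither chelated to a carbonyl group nor flanked by two substituents, and the neutral conditions leave the acetal stereocentre alone.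

**Step 10**
Reactants: 12 depside
Product: 14 1-phenylethyl acetal of the target depsidone (3S at the acetal carbon), via 4-aryloxycyclohexa-2,5-dienone tautomer 13 (not isolated)
Conditions: graphite(+)/Pt(−), undivided cell, constant current (about 2.1 F/mol, 2 mA/cm2), Bu4NBF4 (0.1 M), 2,6‑lutidine (3 equiv), HFIP–CH2Cl2 (1:3), 2 mM, 0 °C
Reagents that add atoms: none
Why: Proposed new method: anodic one‑electron oxidation of the B‑ring phenol (the easier to oxidise, having one ortho carbonyl group against two on ring A) gives a phenoxyl radical with its highest spin density at C‑4, para to O‑7, where the ester tether holds the A‑ring phenol oxygen, so radical–phenol(ate) C–O coupling closes the seven‑membered ring to dienone 13, which tautomerises irreversibly to the phenol; the closest known reaction types are biomimetic phenol oxidative coupling, the MnO2 oxidation of a depside to a depsidone and anodic dehydrogenative phenol coupling in HFIP, and the acetal stereocentre is not involved.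

**Step 11**
Reactants: 14 depsidone acetal
Product: 15 target depsidone, (S) at the lactol carbon
Conditions: H2 (1 atm), 10% Pd/C, EtOAc, 0 °C, short reaction time; filter, evaporate cold
Reagents that add atoms: none
Why: Hydrogenolysis cleaves the unhindered O–CH(Me)Ph benzylic bond, as for a benzyl ether, and not the C‑3–O bonds on the crowded electron‑poor B ring, so the (S) lactol is released with retention under neutral aprotic conditions that do not reduce the hindered aryl aldehyde or the aryl ester.

## Compound list

1 | methyl acetoacetate | COC(=O)CC(C)=O | starting material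
2 | methyl 3,5,7-trioxooctanoate | COC(=O)CC(=O)CC(=O)CC(C)=O | intermediate (not isolated)
3 | methyl orsellinate (methyl 2,4-dihydroxy-6-methylbenzoate) | COC(=O)c1c(C)cc(O)cc1O | intermediate
4 | methyl everninate (methyl 2-hydroxy-4-methoxy-6-methylbenzoate) | COC(=O)c1c(C)cc(OC)cc1O | intermediate
5 | methyl 3-formyl-2-hydroxy-4-methoxy-6-methylbenzoate | COC(=O)c1c(C)cc(OC)c(C=O)c1O | intermediate
6 | 3-formyl-2-hydroxy-4-methoxy-6-methylbenzoic acid | OC(=O)c1c(C)cc(OC)c(C=O)c1O | intermediate
7 | methyl 2,4-diacetoxy-6-methylbenzoate | COC(=O)c1c(C)cc(OC(C)=O)cc1OC(C)=O | intermediate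
8 | methyl 2,4-diacetoxy-6-(dibromomethyl)benzoate | COC(=O)c1c(C(Br)Br)cc(OC(C)=O)cc1OC(C)=O | intermediate
9 | rac‑3,5,7-trihydroxy-2-benzofuran-1(3H)-one | O=C1OC(O)c2cc(O)cc(O)c12 | intermediate
10 | (3R)-5,7-dihydroxy-3-(1-phenylethoxy)-2-benzofuran-1(3H)-one (C‑3 epimer of 11; 1‑phenylethanol auxiliary drawn without its configuration throughout) | Oc1cc(O)c2c(c1)[C@H](OC(C)c1ccccc1)OC2=O | intermediate (not isolated)
11 | (3S)-5,7-dihydroxy-3-(1-phenylethoxy)-2-benzofuran-1(3H)-one | Oc1cc(O)c2c(c1)[C@@H](OC(C)c1ccccc1)OC2=O | intermediate
12 | (3S)-7-hydroxy-1-oxo-3-(1-phenylethoxy)-1,3-dihydro-2-benzofuran-5-yl 3-formyl-2-hydroxy-4-methoxy-6-methylbenzoate | COc1cc(C)c(C(=O)Oc2cc(O)c3c(c2)[C@@H](OC(C)c2ccccc2)OC3=O)c(O)c1C=O | intermediate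
13 | 4-aryloxycyclohexa-2,5-dienone tautomer of 14 (B‑ring C‑4 sp3, C‑7 ketone) | COc1cc(C)c2c(c1C=O)OC1C(OC2=O)=CC(=O)C3=C1[C@@H](OC(C)c1ccccc1)OC3=O | intermediate (not isolated)
14 | target depsidone with the lactol OH as its 1-phenylethyl ether, (S) at the acetal carbon | COc1cc(C)c2c(c1C=O)Oc1c(cc(O)c3c1[C@@H](OC(C)c1ccccc1)OC3=O)OC2=O | intermediate
15 | CNP0216483.1, depsidone with (S)-3-hydroxyphthalide lactol | COc1cc(C)c2c(c1C=O)Oc1c(cc(O)c3c1[C@@H](O)OC3=O)OC2=O | target

## Step count and risks

Total steps: 11. Longest linear sequence: 8 (steps 1, 5, 6, 7, 8, 9, 10, 11).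

**Step 10 (ring‑closing radical C–O coupling).** Three things can go wrong. Both phenols are electron‑poor, hydrogen‑bonded salicylate types and hard to oxidise. Coupling could occur at C‑6 (ortho to O‑7) instead of C‑4 (para). The product phenol, now carrying a para aryloxy group, is easier to oxidise than 12, so the electrolysis should be stopped at partial conversion and 12 recycled. The fallback sets out from 11 and comes back at 14. Brominate 11 with NBS (1 equiv, MeCN, 0 °C) at C‑4, para to the 7‑OH, to give (3S)-4-bromo-5,7-dihydroxy-3-(1-phenylethoxy)-2-benzofuran-1(3H)-one F1. Esterify F1 with 6 as in step 9 to give the bromo depside (3S)-4-bromo-7-hydroxy-1-oxo-3-(1-phenylethoxy)-1,3-dihydro-2-benzofuran-5-yl 3-formyl-2-hydroxy-4-methoxy-6-methylbenzoate F2. Close the ring by intramolecular copper‑catalysed Ullmann etherification (CuI, N,N‑dimethylglycine, Cs2CO3, dioxane, 80 °C) to reach 14, which also fixes the regiochemistry.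

**Step 11 (release of the lactol).** The risks are reduction of the aryl aldehyde, hydrogenolysis of a C‑3–O bond to the phthalide, and epimerisation of the free lactol during isolation. The fallback sets out from 9 and comes back at 15. Run step 8 with the appropriate enantiomer of 1‑(naphthalen‑2‑yl)ethanol in place of 1‑phenylethanol to obtain (3S)-5,7-dihydroxy-3-[1-(naphthalen-2-yl)ethoxy]-2-benzofuran-1(3H)-one F3. Esterify with 6 to the depside (3S)-7-hydroxy-3-[1-(naphthalen-2-yl)ethoxy]-1-oxo-1,3-dihydro-2-benzofuran-5-yl 3-formyl-2-hydroxy-4-methoxy-6-methylbenzoate F4. Cyclise anodically as before to the lactol O‑[1-(naphthalen-2-yl)ethyl] ether of the target F5. Remove the auxiliary oxidatively with DDQ (CH2Cl2 with a trace of water, 0 °C); hydride abstraction at the auxiliary's benzylic carbon releases 15 and 2‑acetonaphthone without hydrogen gas and without breaking a bond to the lactol carbon.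

**Step 9 (esterification).** A salicylic acid with a free ortho OH can give N‑acylurea, self‑condensation and low conversion under carbodiimide activation. The fallback sets out from 6 and comes back at 12. Convert 6 with acetone, TFAA and TFA into 7-methoxy-2,2,5-trimethyl-4-oxo-4H-1,3-benzodioxine-8-carbaldehyde F6. Open F6 with the caesium 5‑phenoxide of 11 (Cs2CO3, THF, 40 °C); attack at the lactone‑type carbonyl expels acetone and gives 12 with its A‑ring phenol already free.

## Further compounds

F1 | step 10 | (3S)-4-bromo-5,7-dihydroxy-3-(1-phenylethoxy)-2-benzofuran-1(3H)-one | Oc1cc(O)c2c(c1Br)[C@@H](OC(C)c1ccccc1)OC2=O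
F2 | step 10 | (3S)-4-bromo-7-hydroxy-1-oxo-3-(1-phenylethoxy)-1,3-dihydro-2-benzofuran-5-yl 3-formyl-2-hydroxy-4-methoxy-6-methylbenzoate | COc1cc(C)c(C(=O)Oc2cc(O)c3c(c2Br)[C@@H](OC(C)c2ccccc2)OC3=O)c(O)c1C=O
F3 | step 11 | (3S)-5,7-dihydroxy-3-[1-(naphthalen-2-yl)ethoxy]-2-benzofuran-1(3H)-one (auxiliary drawn without its configuration in F3–F5) | Oc1cc(O)c2c(c1)[C@@H](OC(C)c1ccc3ccccc3c1)OC2=O
F4 | step 11 | (3S)-7-hydroxy-3-[1-(naphthalen-2-yl)ethoxy]-1-oxo-1,3-dihydro-2-benzofuran-5-yl 3-formyl-2-hydroxy-4-methoxy-6-methylbenzoate | COc1cc(C)c(C(=O)Oc2cc(O)c3c(c2)[C@@H](OC(C)c2ccc4ccccc4c2)OC3=O)c(O)c1C=O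
F5 | step 11 | target depsidone with the lactol OH as its 1-(naphthalen-2-yl)ethyl ether, (S) at the acetal carbon | COc1cc(C)c2c(c1C=O)Oc1c(cc(O)c3c1[C@@H](OC(C)c1ccc4ccccc4c1)OC3=O)OC2=O
F6 | step 9 | 7-methoxy-2,2,5-trimethyl-4-oxo-4H-1,3-benzodioxine-8-carbaldehyde | COc1cc(C)c2c(c1C=O)OC(C)(C)OC2=O
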